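**Retrosynthetic overview**
1. Target ⇐ desilylation at C14 ⇐ Mitsunobu methacrylation with inversion at C8 of the 8α-hydroxy macrocycle.
2. Key step: the C7–C8 bond and the ten-membered ring are closed by SmI2 ketyl-radical addition to the β-carbon of an α-(acetoxymethyl)butenolide; loss of acetate unveils the exo-methylene, and C7 and C8 are set.
3. The seco-aldehyde carries a butenolide made from a γ-hydroxy ynoate (hydroalumination, CH2O aldol, lactonization); C6 comes from a zinc–ProPhenol alkynylation of an enal with methyl propiolate.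
4. The C2–C3 bond, the C2 stereocenter and the E C4=C5 olefin come from a vinylogous Mukaiyama aldol; the cis C1=C10 enal with a masked C8 aldehyde comes from silylated butynediol by trans-hydroalumination/iodination and Negishi coupling.
5. Ring order: butenolide first, then the ten-membered carbocycle.

Assumption: germacrane numbering (C1–C15, lactone C12 to O–C6) is used for locants in the explanations; compounds 1 and 4 are bought as such (the silyl ether and the dioxolane are protecting groups).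

Step 1
Reactants: 1 4-((tert-butyldimethylsilyl)oxy)but-2-yn-1-ol
Product: 3 (Z)-4-((tert-butyldimethylsilyl)oxy)-3-iodobut-2-en-1-ol, via sodium vinylalanate 2 (not isolated)
Conditions: NaAlH2(OCH2CH2OCH3)2 (1.6 equiv), THF, 0 °C to rt; then I2, THF, −78 to 0 °C
Reagents that add atoms: iodine I2, SMILES II
Why: Hydroxyl-directed trans-hydroalumination of the propargylic alcohol puts aluminum on the distal alkyne carbon in a five-membered alkoxyalanate, and iodinolysis with retention gives the Z vinyl iodide (iodine cis to CH2OH), which fixes the C1=C10 geometry.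

Step 2
Reactants: 3 (Z)-4-((tert-butyldimethylsilyl)oxy)-3-iodobut-2-en-1-ol; 4 (1,3-dioxolan-2-ylmethyl)zinc bromide
Product: 5 (E)-3-(((tert-butyldimethylsilyl)oxy)methyl)-4-(1,3-dioxolan-2-yl)but-2-en-1-ol
Conditions: Pd(PPh3)4 (5 mol %), THF, 45 °C
Reagents that add atoms: none
Why: Negishi sp2–sp3 cross-coupling goes with retention at the alkenyl carbon, so the masked C9–C8 acetaldehyde unit ends up cis to the future C2 carbon as the cis ring olefin requires.

Step 3
Reactants: 5 (E)-3-(((tert-butyldimethylsilyl)oxy)methyl)-4-(1,3-dioxolan-2-yl)but-2-en-1-ol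
Product: 6 (E)-3-(((tert-butyldimethylsilyl)oxy)methyl)-4-(1,3-dioxolan-2-yl)but-2-enal
Conditions: MnO2 (15 equiv), CH2Cl2, rt
Reagents that add atoms: none
Why: Allylic oxidation with MnO2 gives the enal without touching the silyl ether or the acetal and without loss of olefin geometry.

Step 4
Reactants: 7 3-methylbut-2-enal
Product: 8 (E)-tert-butyldimethyl((3-methylbuta-1,3-dien-1-yl)oxy)silane
Conditions: t-BuMe2SiOTf, Et3N, Et2O, 0 °C to rt
Reagents that add atoms: tert-butyldimethylsilyl triflate, SMILES CC(C)(C)[Si](C)(C)OS(=O)(=O)C(F)(F)F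
Why: Soft enolization (O-silylation, then γ-deprotonation) of the enal gives the E silyl dienol ether needed for the vinylogous Mukaiyama aldol.

Step 5
Reactants: 6 (E)-3-(((tert-butyldimethylsilyl)oxy)methyl)-4-(1,3-dioxolan-2-yl)but-2-enal; 8 (E)-tert-butyldimethyl((3-methylbuta-1,3-dien-1-yl)oxy)silane
Product: 9 (2E,5S,6E)-7-(((tert-butyldimethylsilyl)oxy)methyl)-8-(1,3-dioxolan-2-yl)-5-hydroxy-3-methylocta-2,6-dienal
Conditions: N-tosyl-(R)-tryptophan-derived B-phenyl oxazaborolidinone (1.0 equiv), i-PrOH (1.2 equiv), EtCN, −78 °C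
Reagents that add atoms: none
Why: In this vinylogous Mukaiyama aldol the boron Lewis acid activates only the aldehyde, the dienol ether reacts at its terminal γ-carbon in the s-trans form to give the E C4=C5 enal directly, and the chiral promoter (the enantiomer that leaves the aldehyde Si face open is used) sets C2 as S.

Step 6
Reactants: 9 (2E,5S,6E)-7-(((tert-butyldimethylsilyl)oxy)methyl)-8-(1,3-dioxolan-2-yl)-5-hydroxy-3-methylocta-2,6-dienal; 10 methyl propiolate
Product: 12 methyl (4R,5E,8S,9E)-10-(((tert-butyldimethylsilyl)oxy)methyl)-11-(1,3-dioxolan-2-yl)-4,8-dihydroxy-6-methylundeca-5,9-dien-2-ynoate, via methylzinc acetylide 11 (not isolated)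
Conditions: (S,S)-ProPhenol (20 mol %), Me2Zn (3.5 equiv), Ph3P=O (40 mol %), toluene, 4 °C
Reagents that add atoms: none
Why: In this zinc–ProPhenol asymmetric alkynylation the dinuclear zinc alkoxide binds the enal and delivers the zinc acetylide to the aldehyde Si face (the ligand antipode is chosen accordingly), which sets C6 as R while the free C2 hydroxyl only becomes its zinc alkoxide.

Step 7
Reactants: 12 methyl (4R,5E,8S,9E)-10-(((tert-butyldimethylsilyl)oxy)methyl)-11-(1,3-dioxolan-2-yl)-4,8-dihydroxy-6-methylundeca-5,9-dien-2-ynoate; 13 formaldehyde (monomer from cracked paraformaldehyde)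
Product: 16 (R)-5-((1E,4S,5E)-6-(((tert-butyldimethylsilyl)oxy)methyl)-7-(1,3-dioxolan-2-yl)-4-hydroxy-2-methylhepta-1,5-dien-1-yl)-3-(hydroxymethyl)furan-2(5H)-one, via vinylalane 14 (not isolated), via triol ester 15 (not isolated)
Conditions: i-Bu2AlH (4.5 equiv), HMPA (5 equiv), THF, 0 °C; then CH2O (monomer in THF), −20 °C to rt; aq. work-up, then PPTS (cat.), CH2Cl2, rt
Reagents that add atoms: none
Why: Conjugate syn-hydroalumination of the ynoate (vinylalumination) gives the α-aluminio enoate with the ester cis to C6, aldol trapping with formaldehyde at the α-carbon with retention installs C13, and the cis γ-hydroxy ester lactonizes to the butenolide without touching C6 or C2.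

Step 8
Reactants: 16 (R)-5-((1E,4S,5E)-6-(((tert-butyldimethylsilyl)oxy)methyl)-7-(1,3-dioxolan-2-yl)-4-hydroxy-2-methylhepta-1,5-dien-1-yl)-3-(hydroxymethyl)furan-2(5H)-one
Product: 17 ((R)-5-((1E,4S,5E)-4-acetoxy-6-(((tert-butyldimethylsilyl)oxy)methyl)-7-(1,3-dioxolan-2-yl)-2-methylhepta-1,5-dien-1-yl)-2-oxo-2,5-dihydrofuran-3-yl)methyl acetate
Conditions: Ac2O, pyridine, CH2Cl2, 0 °C to rt
Reagents that add atoms: acetic anhydride, SMILES CC(=O)OC(C)=O
Why: O-acetylation installs the C2 acetate of the target and at the same time turns the C13 hydroxyl into the allylic leaving group for the key step; DMAP is left out to avoid allylic substitution and epimerization at the butenolide γ-carbon.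

Step 9
Reactants: 17 ((R)-5-((1E,4S,5E)-4-acetoxy-6-(((tert-butyldimethylsilyl)oxy)methyl)-7-(1,3-dioxolan-2-yl)-2-methylhepta-1,5-dien-1-yl)-2-oxo-2,5-dihydrofuran-3-yl)methyl acetate
Product: 19 ((R)-5-((1E,4S,5E)-4-acetoxy-6-(((tert-butyldimethylsilyl)oxy)methyl)-2-methyl-8-oxoocta-1,5-dien-1-yl)-2-oxo-2,5-dihydrofuran-3-yl)methyl acetate, via collidinium salt 18 (not isolated)
Conditions: Et3SiOTf (2 equiv), 2,4,6-collidine (3 equiv), CH2Cl2, 0 °C; then H2O
Reagents that add atoms: water, SMILES O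
Why: Silyl triflate/collidine acetal cleavage through a pyridinium N,O-acetal that water hydrolyzes is essentially neutral, so the β,γ-unsaturated aldehyde is released without conjugation and the silyl ether, the acetates and the butenolide survive.

Step 10
Reactants: 19 ((R)-5-((1E,4S,5E)-4-acetoxy-6-(((tert-butyldimethylsilyl)oxy)methyl)-2-methyl-8-oxoocta-1,5-dien-1-yl)-2-oxo-2,5-dihydrofuran-3-yl)methyl acetate
Product: 22 (3aR,4S,6E,8S,10E,11aR)-6-(((tert-butyldimethylsilyl)oxy)methyl)-4-hydroxy-10-methyl-3-methylidene-2-oxo-2,3,3a,4,5,8,9,11a-octahydrocyclodeca[b]furan-8-yl acetate, via ketyl radical 20 (not isolated), via samarium enolate 21 (not isolated)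
Conditions: SmI2 (2.5 equiv, 0.02 M in THF), slow addition of 19 over 8 h (final 2 mM), 0 °C; then aq. NH4Cl
Reagents that add atoms: none
Why: Proposed new method: divalent samarium reduces the aldehyde to a ketyl radical that adds 10-endo to the butenolide β-carbon C7 on the face anti to the C6 side chain (trans-fused lactone, 7R), the α-carbonyl radical is reduced to a trivalent samarium enolate that expels acetate to give the exo-methylene, and the bulky samarium-bound ketyl oxygen is expected to sit outside the forming ring with H8 under the lactone so that the 8α (8S) alcohol results; the closest known reactions are SmI2 ketyl–olefin cyclizations onto unsaturated lactones, SmI2 medium-ring Barbier and Reformatsky closures, and radical addition–elimination on 2-(acyloxymethyl)acrylates.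

Step 11
Reactants: 22 (3aR,4S,6E,8S,10E,11aR)-6-(((tert-butyldimethylsilyl)oxy)methyl)-4-hydroxy-10-methyl-3-methylidene-2-oxo-2,3,3a,4,5,8,9,11a-octahydrocyclodeca[b]furan-8-yl acetate; 23 methacrylic acid
Product: 25 (3aR,4R,6E,8S,10E,11aR)-8-acetoxy-6-(((tert-butyldimethylsilyl)oxy)methyl)-10-methyl-3-methylidene-2-oxo-2,3,3a,4,5,8,9,11a-octahydrocyclodeca[b]furan-4-yl 2-methylprop-2-enoate, via alkoxyphosphonium salt 24 (not isolated)
Conditions: PPh3 (2 equiv), diisopropyl azodicarboxylate (2 equiv), toluene, 0 °C to rt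
Reagents that add atoms: none
Why: In this Mitsunobu esterification methacrylate displaces the alkoxyphosphonium group by SN2 with inversion, which turns the 8S alcohol into the 8R (8β) methacrylate of the target in one operation.

Step 12
Reactants: 25 (3aR,4R,6E,8S,10E,11aR)-8-acetoxy-6-(((tert-butyldimethylsilyl)oxy)methyl)-10-methyl-3-methylidene-2-oxo-2,3,3a,4,5,8,9,11a-octahydrocyclodeca[b]furan-4-yl 2-methylprop-2-enoate
Product: 26 (3aR,4R,6E,8S,10E,11aR)-8-acetoxy-6-(hydroxymethyl)-10-methyl-3-methylidene-2-oxo-2,3,3a,4,5,8,9,11a-octahydrocyclodeca[b]furan-4-yl 2-methylprop-2-enoate (CNP0138477.2)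
Conditions: HF·pyridine, pyridine, THF, 0 °C to rt
Reagents that add atoms: none
Why: Buffered fluoride desilylation of the primary allylic silyl ether leaves the acetate, the methacrylate and the α-methylene lactone intact and does not touch any of the four stereocenters.

**Compound list**
1 | 4-((tert-butyldimethylsilyl)oxy)but-2-yn-1-ol | OCC#CCO[Si](C)(C)C(C)(C)C | starting material
2 | sodium cyclic alkoxy(vinyl)alanate from 1 (Al on the carbon bearing CH2OSi) | COCCO[Al-]1(OCCOC)OCC=C1CO[Si](C)(C)C(C)(C)C.[Na+] | intermediate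
3 | (Z)-4-((tert-butyldimethylsilyl)oxy)-3-iodobut-2-en-1-ol | OC/C=C(\I)CO[Si](C)(C)C(C)(C)C | intermediate
4 | (1,3-dioxolan-2-ylmethyl)zinc bromide | Br[Zn]CC1OCCO1 | starting material
5 | (E)-3-(((tert-butyldimethylsilyl)oxy)methyl)-4-(1,3-dioxolan-2-yl)but-2-en-1-ol | OC/C=C(\CC1OCCO1)CO[Si](C)(C)C(C)(C)C | intermediate
6 | (E)-3-(((tert-butyldimethylsilyl)oxy)methyl)-4-(1,3-dioxolan-2-yl)but-2-enal | O=C/C=C(\CC1OCCO1)CO[Si](C)(C)C(C)(C)C | intermediate
7 | 3-methylbut-2-enal | CC(C)=CC=O | starting material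
8 | (E)-tert-butyldimethyl((3-methylbuta-1,3-dien-1-yl)oxy)silane | C=C(C)/C=C/O[Si](C)(C)C(C)(C)C | intermediate
9 | (2E,5S,6E)-7-(((tert-butyldimethylsilyl)oxy)methyl)-8-(1,3-dioxolan-2-yl)-5-hydroxy-3-methylocta-2,6-dienal | O=C/C=C(C)/C[C@H](O)/C=C(\CC1OCCO1)CO[Si](C)(C)C(C)(C)C | intermediate
10 | methyl propiolate | C#CC(=O)OC | starting material
11 | methylzinc acetylide of methyl propiolate | C[Zn]C#CC(=O)OC | intermediate
12 | methyl (4R,5E,8S,9E)-10-(((tert-butyldimethylsilyl)oxy)methyl)-11-(1,3-dioxolan-2-yl)-4,8-dihydroxy-6-methylundeca-5,9-dien-2-ynoate | COC(=O)C#C[C@H](O)/C=C(C)/C[C@H](O)/C=C(\CC1OCCO1)CO[Si](C)(C)C(C)(C)C | intermediate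
13 | formaldehyde | C=O | starting material
14 | α-(diisobutylaluminio) enoate of 12 as its bis(diisobutylaluminum alkoxide), ester cis to C6 | COC(=O)/C([Al](CC(C)C)CC(C)C)=C\[C@H](O[Al](CC(C)C)CC(C)C)/C=C(C)/C[C@H](O[Al](CC(C)C)CC(C)C)/C=C(\CC1OCCO1)CO[Si](C)(C)C(C)(C)C | intermediate
15 | methyl (2Z,4R,5E,8S,9E)-10-(((tert-butyldimethylsilyl)oxy)methyl)-11-(1,3-dioxolan-2-yl)-4,8-dihydroxy-2-(hydroxymethyl)-6-methylundeca-2,5,9-trienoate | COC(=O)/C(CO)=C\[C@H](O)/C=C(C)/C[C@H](O)/C=C(\CC1OCCO1)CO[Si](C)(C)C(C)(C)C | intermediate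
16 | (R)-5-((1E,4S,5E)-6-(((tert-butyldimethylsilyl)oxy)methyl)-7-(1,3-dioxolan-2-yl)-4-hydroxy-2-methylhepta-1,5-dien-1-yl)-3-(hydroxymethyl)furan-2(5H)-one | OCC1=C[C@@H](/C=C(C)/C[C@H](O)/C=C(\CC2OCCO2)CO[Si](C)(C)C(C)(C)C)OC1=O | intermediate
17 | ((R)-5-((1E,4S,5E)-4-acetoxy-6-(((tert-butyldimethylsilyl)oxy)methyl)-7-(1,3-dioxolan-2-yl)-2-methylhepta-1,5-dien-1-yl)-2-oxo-2,5-dihydrofuran-3-yl)methyl acetate | CC(=O)OCC1=C[C@@H](/C=C(C)/C[C@H](OC(C)=O)/C=C(\CC2OCCO2)CO[Si](C)(C)C(C)(C)C)OC1=O | intermediate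
18 | N-(1-alkoxyalkyl)-2,4,6-trimethylpyridinium triflate from 17 (C8 carries the collidinium and the OCH2CH2OSiEt3 group) | CC(=O)OCC1=C[C@@H](/C=C(C)/C[C@H](OC(C)=O)/C=C(\CC(OCCO[Si](CC)(CC)CC)[n+]2c(C)cc(C)cc2C)CO[Si](C)(C)C(C)(C)C)OC1=O.[O-]S(=O)(=O)C(F)(F)F | intermediate
19 | ((R)-5-((1E,4S,5E)-4-acetoxy-6-(((tert-butyldimethylsilyl)oxy)methyl)-2-methyl-8-oxoocta-1,5-dien-1-yl)-2-oxo-2,5-dihydrofuran-3-yl)methyl acetate | CC(=O)OCC1=C[C@@H](/C=C(C)/C[C@H](OC(C)=O)/C=C(\CC=O)CO[Si](C)(C)C(C)(C)C)OC1=O | intermediate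
20 | samarium-bound ketyl radical at C8 of 19 | CC(=O)OCC1=C[C@@H](/C=C(C)/C[C@H](OC(C)=O)/C=C(\C[CH]O[Sm](I)I)CO[Si](C)(C)C(C)(C)C)OC1=O | intermediate
21 | cyclized trivalent samarium lactone enolate (C7–C8 bond formed, C13 acetate still present, C8 samarium alkoxide) | I[Sm](I)O[C@H]1C/C(CO[Si](C)(C)C(C)(C)C)=C\[C@@H](OC(C)=O)C/C(C)=C/[C@H]2OC(O[Sm](I)I)=C(COC(C)=O)[C@@H]21 | intermediate
22 | (3aR,4S,6E,8S,10E,11aR)-6-(((tert-butyldimethylsilyl)oxy)methyl)-4-hydroxy-10-methyl-3-methylidene-2-oxo-2,3,3a,4,5,8,9,11a-octahydrocyclodeca[b]furan-8-yl acetate (8α-alcohol) | O[C@H]1C/C(CO[Si](C)(C)C(C)(C)C)=C\[C@@H](OC(C)=O)C/C(C)=C/[C@H]2OC(=O)C(=C)[C@@H]21 | intermediate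
23 | methacrylic acid | C=C(C)C(=O)O | starting material
24 | alkoxytriphenylphosphonium methacrylate of 22 | c1ccccc1[P+](c1ccccc1)(c1ccccc1)O[C@H]1C/C(CO[Si](C)(C)C(C)(C)C)=C\[C@@H](OC(C)=O)C/C(C)=C/[C@H]2OC(=O)C(=C)[C@@H]21.C=C(C)C(=O)[O-] | intermediate
25 | (3aR,4R,6E,8S,10E,11aR)-8-acetoxy-6-(((tert-butyldimethylsilyl)oxy)methyl)-10-methyl-3-methylidene-2-oxo-2,3,3a,4,5,8,9,11a-octahydrocyclodeca[b]furan-4-yl 2-methylprop-2-enoate | C=C(C)C(=O)O[C@@H]1C/C(CO[Si](C)(C)C(C)(C)C)=C\[C@@H](OC(C)=O)C/C(C)=C/[C@H]2OC(=O)C(=C)[C@@H]21 | intermediate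
26 | (3aR,4R,6E,8S,10E,11aR)-8-acetoxy-6-(hydroxymethyl)-10-methyl-3-methylidene-2-oxo-2,3,3a,4,5,8,9,11a-octahydrocyclodeca[b]furan-4-yl 2-methylprop-2-enoate | C=C(C)C(=O)O[C@@H]1C/C(CO)=C\[C@@H](OC(C)=O)C/C(C)=C/[C@H]2OC(=O)C(=C)[C@@H]21 | target

**Totals and risks**

Total: 12 steps. Longest linear sequence: 11 steps (1 to 26 through steps 1–3 and 5–12; step 4 is a one-step side branch).

The three steps most likely to fail:

Step 7. Hydroalumination of an ynoate that carries a free γ-alkoxide may give trans-addition or ester reduction instead of the cis α-aluminio enoate. The fallback sets out from 12: zerovalent-palladium-catalyzed syn-hydrostannation (Bu3SnH, Pd(PPh3)4, THF, 0 °C) gives the α-stannyl cis-enoate F1, which lactonizes in the flask to the 3-(tributylstannyl)butenolide diol F2. Iododestannylation (I2, CH2Cl2, −78 °C) gives the 3-iodobutenolide diol F3. Stille hydroxymethylation with Bu3SnCH2OH (Pd(PPh3)4, dioxane, 80 °C) comes back to the route at 16.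

Step 10. A ten-membered ketyl–olefin closure has no direct precedent; pinacol coupling, simple aldehyde reduction or direct reduction of the activated allylic acetate may win. The fallback sets out from 19: MgBr2·OEt2 (CH2Cl2, 0 °C) exchanges the activated allylic acetate for bromide to give the 3-(bromomethyl)butenolide aldehyde F4. CrCl2 (THF, high dilution, rt) then closes the same C7–C8 bond by a Nozaki–Hiyama allylation through a chair organochromium transition state (attack at C7 with allylic transposition), which restores the exo-methylene and comes back to the route at 22.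

Step 11. SN2 displacement at a ring carbon next to the lactone may lose to elimination. The fallback sets out from 22: Dess–Martin periodinane (NaHCO3, CH2Cl2, 0 °C) gives the C8 ketone F5. Luche reduction (NaBH4, CeCl3·7H2O, MeOH, −78 °C) delivers hydride from the open outer face to give the 8β-alcohol F6. Acylation with methacrylic anhydride and DMAP (CH2Cl2, 0 °C) comes back to the route at 25. The same acylation applies directly if step 10 delivers the 8β-alcohol F6 instead of 22.

Further compounds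
F1 | step 7 | methyl (2E)-α-(tributylstannyl) cis-enoate diol from syn-hydrostannation of 12 (not isolated) | COC(=O)/C([Sn](CCCC)(CCCC)CCCC)=C\[C@H](O)/C=C(C)/C[C@H](O)/C=C(\CC1OCCO1)CO[Si](C)(C)C(C)(C)C
F2 | step 7 | (R)-5-((1E,4S,5E)-6-(((tert-butyldimethylsilyl)oxy)methyl)-7-(1,3-dioxolan-2-yl)-4-hydroxy-2-methylhepta-1,5-dien-1-yl)-3-(tributylstannyl)furan-2(5H)-one | CCCC[Sn](CCCC)(CCCC)C1=C[C@@H](/C=C(C)/C[C@H](O)/C=C(\CC2OCCO2)CO[Si](C)(C)C(C)(C)C)OC1=O
F3 | step 7 | (R)-5-((1E,4S,5E)-6-(((tert-butyldimethylsilyl)oxy)methyl)-7-(1,3-dioxolan-2-yl)-4-hydroxy-2-methylhepta-1,5-dien-1-yl)-3-iodofuran-2(5H)-one | IC1=C[C@@H](/C=C(C)/C[C@H](O)/C=C(\CC2OCCO2)CO[Si](C)(C)C(C)(C)C)OC1=O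
F4 | step 10 | (2S,3E,6E)-7-((R)-4-(bromomethyl)-5-oxo-2,5-dihydrofuran-2-yl)-3-(((tert-butyldimethylsilyl)oxy)methyl)-6-methyl-1-oxohepta-3,6-dien-... written from the butenolide: (1E,4S,5E)-1-((R)-4-(bromomethyl)-5-oxo-2,5-dihydrofuran-2-yl)-6-(((tert-butyldimethylsilyl)oxy)methyl)-2-methyl-8-oxoocta-1,5-dien-4-yl acetate | BrCC1=C[C@@H](/C=C(C)/C[C@H](OC(C)=O)/C=C(\CC=O)CO[Si](C)(C)C(C)(C)C)OC1=O
F5 | step 11 | C8 ketone of 22 (6-(((tert-butyldimethylsilyl)oxy)methyl)-10-methyl-3-methylidene-2,4-dioxo macrocycle, C2 acetate retained) | O=C1C/C(CO[Si](C)(C)C(C)(C)C)=C\[C@@H](OC(C)=O)C/C(C)=C/[C@H]2OC(=O)C(=C)[C@@H]21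
F6 | step 11 | (3aR,4R,6E,8S,10E,11aR)-6-(((tert-butyldimethylsilyl)oxy)methyl)-4-hydroxy-10-methyl-3-methylidene-2-oxo-2,3,3a,4,5,8,9,11a-octahydrocyclodeca[b]furan-8-yl acetate (8β-alcohol) | O[C@@H]1C/C(CO[Si](C)(C)C(C)(C)C)=C\[C@@H](OC(C)=O)C/C(C)=C/[C@H]2OC(=O)C(=C)[C@@H]21
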